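## Analysis of the target

Compound 26 is a flavone. Ring A (benzene) is fused to ring C (4-pyranone), and ring B sits on C2. All skeletal atoms are sp2, so there is no stereocentre. The task is to place and tell apart eight oxygen substituents: four hydroxyls (C5, C7, C3', C5') and four methyl ethers (C3, C6, C8, C4').

Ring A is hexasubstituted, and hydroxyl and methoxy alternate from C5 to C8. Selective methylation or demethylation of a polyphenol cannot deliver this pattern. The competing sites differ too little, and Lewis acids that free one oxygen also attack the methoxy groups near the chelating C4 carbonyl.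

The free polyphenol is electron-rich and oxidises easily as its phenoxide, so the hydroxyls should be unmasked last and under acid. The C3 oxygen is usually added by oxidising a finished chalcone or flavone, which is unattractive next to so electron-rich a ring A.

The strategy rests on what appears when O1–C2 is opened. Ring A becomes a 2,4,6-trioxygenated 3,5-dimethoxyphenyl group with a mirror plane through C4a and C7, so the oxygens on C5 and C8a are interchangeable. C4 is then a single carbonyl carbon between C4a and C3. C3 with its methoxy group, C2 and the equally symmetric ring B together form an aryl methoxymethyl ketone.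

## Retrosynthetic reasoning

**O1–C2 (26 ⇒ 25 ⇒ 24).** Ring C is opened at O1–C2 and the five phenolic oxygens are masked again as methoxymethyl acetals. This leads through the free diketone 25 to the protected open-chain 2-methoxy-1,3-diketone 24.
- The cut belongs here because the closing oxygen can be either ortho hydroxyl of 25, and both give the same flavone.
- For the same reason, an acid-induced ring opening and re-closure of the Wessely–Moser type is degenerate.
- The diketone already has the flavone oxidation level, so the forward step is a single acid treatment. It strips five identical acetals and cyclodehydrates, with no redox chemistry on the electron-rich rings.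

**C4a–C4 and C4–C3 (24 ⇒ 12 + 21 + 20).** Both bonds at C4 are cut together, giving aryl iodide 12, carbon monoxide 21 and methoxymethyl ketone 20.
- Cutting C2–C3 instead would call for a ring A acyl piece with one free ortho hydroxyl. That would destroy the mirror plane and force the three ring A oxygens to be differentiated.
- With C4 supplied by 21, the ring A partner needs only a halogen at its one open position, and C3 arrives already methoxylated.
- The gain is a convergent union of two symmetric halves.
- In the forward step, carbonylation must outrun direct arylation, and acylation must end on carbon rather than on oxygen.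

**C4a–I (12 ⇒ 11 ⇒ 10).** The only ring hydrogen of 10 lies between two acetal oxygens. Directed metalation to 11 and capture by an electrophilic iodine source involve no regiochemical choice.

**C8–O and C6–O (10 ⇒ 9 ⇒ 6 ⇒ 5 ⇒ 2 ⇒ 1).** The two methoxy oxygens are removed one after the other. Each is installed by the same pair of operations: metalation between two acetal oxygens with boron-to-oxygen oxidation (7/8 to 9, and 3/4 to 5), followed by O-methylation.
- At every stage all open positions are symmetry-equivalent, so one product is possible each time.
- The sequence ends at the triacetal 2 of phloroglucinol 1.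
- A ring that already carries the two methoxy groups and a carboxyl group would need two hydroxylations meta to each other plus excision of a carbon substituent, which is longer and less certain.

**C2–C3 side of the ketone (20 ⇒ 19 ⇒ 15 + 16).** The aroyl–CH(OMe) bond is cut after a removable ester is added back at C3. Ester 15 has no α-hydrogen and can act only as acceptor. Methyl methoxyacetate 16 supplies C3 together with its methoxy group. The forward steps are a crossed Claisen condensation and a neutral dealkoxycarbonylation.

**Protection of ring B (15 ⇒ 14 ⇒ 13).** The two equivalent phenols of 14 are masked with the same acetal as ring A, so one reagent clears all five at the end. Ester 14 comes from the commercial acid 13.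

## Alternatives that were turned down

Alternative 1: Ring A is dismantled completely. C5 to C8 come from a four-membered ring, and C4a and C8a come from C5 and C6 of a finished 2-aryl-3-methoxypyran-4-one.
- *Forward key step.* The bromopyranone A4 would be metalated at C5 and added to one carbonyl of the mixed squarate A3 to give the cyclobutenol A1. On heating, A1 should open in a 4π electrocyclic step to a dienylketene. The ketene carbon should bond to C8a in a 6π closure (bond C8–C8a), and tautomerisation should give the 5,8-hydroquinone A2.
- *For it.* All four ring A oxygens arrive with the squarate. The key step needs neither metal nor gas, and it closes a ring, which the chosen key step does not. On these points it is the stronger plan.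
- *Against it.* The C6/C7 pattern is fixed when the nucleophile chooses between the two carbonyls of A3. These differ only in a methoxy versus an isopropoxy neighbour, so the isomer with C6 and C7 exchanged must be expected. A 5-metalated pyranone carries its own electrophilic enone, and A4 is itself a multistep target.
- *After the key step.* A2 is an oxidation-prone hydroquinone. It still needs selective methylation at O8, which is plausible because the C5 hydroxyl is chelated. It then needs cleavage of three isopropyl ethers by a boron halide, which endangers the methoxy groups at C3 and C6 near the chelating carbonyl.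
- *Comparison.* The chosen route replaces these decisions by symmetry. Iodide 12 offers no regiochemical choice, all five masks are the same acetal, and only one step follows the key step.

Alternative 2: The cut is C4a–C8a, which unrolls ring A into the polyketide-like triketo ester A5.
- *Forward key step.* Methoxide would deprotonate the C4a methylene between two carbonyls. This carbanion would attack the terminal ester carbon in the Claisen mode, and enolisation would give the phloroglucinol ring of the α-methoxychalcone A6.
- *For it.* Ring A is made fully substituted from acyclic pieces with a cheap base and no aromatic functionalisation. It needs no ring A protecting groups, and it profits from the same ring A symmetry in the later closure. On paper it is the shorter and more elegant way to ring A.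
- *Against it.* A5 has four carbonyl groups, several kinds of acidic C–H and two labile stereocentres. Without an enzyme, such chains close just as readily by aldol condensation to resorcylates or by O-acylation to 4-hydroxy-2-pyranones, and nothing in A5 biases it towards the Claisen mode. Building the chain by repeated acylation of α-methoxy enolates is long and prone to retro-Claisen cleavage.
- *After the key step.* A6 is only at the chalcone oxidation level. An oxidative ring closure must be run next to a free, highly oxidisable trihydroxy ring before the benzyl ethers are removed.
- *Comparison.* The chosen route reaches the diketone oxidation level directly, so ring closure is a mere dehydration. Its precursors are stable aromatic compounds of predictable reactivity.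

Alternative 3: C3–C4 and O1–C2 are cut together, so ring C is removed in a formal [4+2] sense.
- *Forward key step.* Irradiation of the benzodioxinone A7 would extrude the ketone of its acetonide and leave the quinoketene A9. The silyl enol ether A8 would add with its nucleophilic carbon (C3) to the ketene carbon (C4) and with its silyloxy carbon (C2) to the ring oxygen (O1). Acidic work-up would eliminate silanol to give the tetrabenzyl flavone A10, which hydrogenolysis would unmask.
- *For it.* The polarity is matched. Two bonds and ring C form in one step, which is clearly more than the chosen key step achieves. No metal or gas is needed, and the final hydrogenolysis is milder than hot acid.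
- *Against it.* A7 derives from a fully substituted salicylic acid in which one ortho oxygen is tied into the acetonide and the other is benzylated. Ring A symmetry is therefore given up, and carboxylation, ketalisation and differentiation all cost steps. Such ketenes are trapped reliably by oxygen and nitrogen nucleophiles. Capture by a trisubstituted enol ether must compete with dimerisation and traces of moisture.
- *Photochemical risk.* A10 absorbs in the same region as A7. It also carries a photoreactive pair, the C4 carbonyl and the C3 methoxy group, which is set up for hydrogen abstraction. The product is therefore at risk under the conditions that form it.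
- *Comparison.* The chosen route keeps the mirror plane until the last step, runs thermally within a known reaction type, and uses the same kind of ring B ketone.

Key step: step 11

Assumption: 24 and 25 are drawn as chelated enols. Each equilibrates with its diketo tautomer, whose C3 centre is configurationally labile and becomes sp2 in 26, so the tautomer ratio has no consequence.

## Route

Step 1
Reactants: 1 phloroglucinol (benzene-1,3,5-triol, anhydrous)
Product: 2 1,3,5-tris(methoxymethoxy)benzene
Conditions: NaH, MOMCl, DMF, 0 °C → rt
Reagents that add atoms: chloromethyl methyl ether (MOMCl), COCCl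
Why: Williamson-type O-alkylation of the triphenoxide; the hard, oxocarbenium-like electrophile should react at oxygen rather than at carbon of the ambident anion. The three acetals serve both as protecting groups and as directing groups for all three later metalations.

Step 2
Reactants: 2 1,3,5-tris(methoxymethoxy)benzene
Product: 5 2,4,6-tris(methoxymethoxy)phenol, via aryllithium 3 (not isolated), via arylboronate 4 (not isolated)
Conditions: n-BuLi, THF, 0 °C; B(OMe)3, −78 °C → rt; AcOH, 30% aq. H2O2, 0 °C → rt
Reagents that add atoms: hydrogen peroxide, OO
Why: Directed ortho-metalation followed by boration and peroxide oxidation (1,2-shift of aryl from boron to oxygen). The three ring hydrogens are equivalent and each lies between two coordinating acetal oxygens, so one aryllithium can form. The weakly acidic oxidation keeps the electron-rich phenol protonated and leaves the acetals intact.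

Step 3
Reactants: 5 2,4,6-tris(methoxymethoxy)phenol
Product: 6 2-methoxy-1,3,5-tris(methoxymethoxy)benzene
Conditions: MeI, K2CO3, acetone, reflux
Reagents that add atoms: iodomethane, CI
Why: Williamson ether synthesis on the only free hydroxyl; acetals are inert to carbonate base.

Step 4
Reactants: 6 2-methoxy-1,3,5-tris(methoxymethoxy)benzene
Product: 9 3-methoxy-2,4,6-tris(methoxymethoxy)phenol, via aryllithium 7 (not isolated), via arylboronate 8 (not isolated)
Conditions: n-BuLi, THF, 0 °C; B(OMe)3, −78 °C → rt; AcOH, 30% aq. H2O2, 0 °C → rt
Reagents that add atoms: hydrogen peroxide, OO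
Why: Second directed ortho-metalation, boration and oxidation. The two remaining ring hydrogens of 6 are related by its mirror plane and each is again flanked by two acetal oxygens, so a single phenol should result.

Step 5
Reactants: 9 3-methoxy-2,4,6-tris(methoxymethoxy)phenol
Product: 10 2,4-dimethoxy-1,3,5-tris(methoxymethoxy)benzene
Conditions: MeI, K2CO3, DMF, rt → 40 °C
Reagents that add atoms: iodomethane, CI
Why: Williamson ether synthesis; the small electrophile and the polar solvent should overcome the crowding by the two ortho acetal groups.

Step 6
Reactants: 10 2,4-dimethoxy-1,3,5-tris(methoxymethoxy)benzene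
Product: 12 2-iodo-4,6-dimethoxy-1,3,5-tris(methoxymethoxy)benzene, via aryllithium 11 (not isolated)
Conditions: n-BuLi, THF, 0 °C; I2, THF, −78 °C → rt
Reagents that add atoms: iodine, II
Why: Directed ortho-metalation and iodination at the last ring C–H, which lies between two acetal oxygens. The acid-free conditions spare the acetals, which an electrophilic iodination might not.

Step 7
Reactants: 13 3,5-dihydroxy-4-methoxybenzoic acid
Product: 14 methyl 3,5-dihydroxy-4-methoxybenzoate
Conditions: MeOH, H2SO4 (cat.), reflux
Reagents that add atoms: methanol, CO
Why: Fischer esterification; phenols and the aryl methyl ether are untouched.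

Step 8
Reactants: 14 methyl 3,5-dihydroxy-4-methoxybenzoate
Product: 15 methyl 4-methoxy-3,5-bis(methoxymethoxy)benzoate
Conditions: MOMCl, i-Pr2NEt, CH2Cl2, 0 °C → rt
Reagents that add atoms: chloromethyl methyl ether (MOMCl), COCCl
Why: O-alkylation of two equivalent phenols under amine base, which leaves the ester alone. The same acetal as on ring A is chosen so that one reagent removes all five at the end.

Step 9
Reactants: 15 methyl 4-methoxy-3,5-bis(methoxymethoxy)benzoate, 16 methyl methoxyacetate
Product: 19 methyl 2-methoxy-3-[4-methoxy-3,5-bis(methoxymethoxy)phenyl]-3-oxopropanoate (racemic), via lithium enolate 17 (not isolated), via lithium ketoester enolate 18 (not isolated)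
Conditions: 16 (2 equiv), LiN(i-Pr)2 (2 equiv), THF, −78 °C; 15, −78 → 0 °C; AcOH
Reagents that add atoms: none
Why: Crossed Claisen condensation. Ester 15 has no α-hydrogen and can act only as acceptor, and 17 is formed completely in the cold, so self-condensation of 16 is held back. The released methoxide deprotonates 19 to the chelated enolate 18, which pulls the equilibrium. The new centre is racemic and is deleted in step 10.

Step 10
Reactants: 19 methyl 2-methoxy-3-[4-methoxy-3,5-bis(methoxymethoxy)phenyl]-3-oxopropanoate
Product: 20 2-methoxy-1-[4-methoxy-3,5-bis(methoxymethoxy)phenyl]ethanone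
Conditions: LiCl, H2O, DMSO, 120 °C
Reagents that add atoms: none
Why: Krapcho dealkoxycarbonylation. Chloride removes the ester methyl group by SN2 attack, the β-keto carboxylate loses CO2, and water protonates the enolate. The medium stays near neutral, so both acetals should survive.

Step 11
Reactants: 12 2-iodo-4,6-dimethoxy-1,3,5-tris(methoxymethoxy)benzene, 20 2-methoxy-1-[4-methoxy-3,5-bis(methoxymethoxy)phenyl]ethanone, 21 carbon monoxide
Product: 24 (E)-1-[3,5-dimethoxy-2,4,6-tris(methoxymethoxy)phenyl]-3-hydroxy-2-methoxy-3-[4-methoxy-3,5-bis(methoxymethoxy)phenyl]prop-2-en-1-one (chelated enol of the protected 2-methoxy-1,3-diketone), via sodium enolate 22 (not isolated), via sodium diketonate 23 (not isolated)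
Conditions: 20 (2.1 equiv), NaN(SiMe3)2 (2.0 equiv), THF, 0 °C; then 12 (1 equiv), Pd(OAc)2 (5 mol %), 1,3-bis(diphenylphosphino)propane (7.5 mol %), CO (1 atm), THF–1,4-dioxane, 70 °C; AcOH
Reagents that add atoms: none
Why: This is the palladium-catalysed carbonylative α-arylation of a ketone with an aryl iodide, the known three-component route to 1,3-diketones, applied here to a more crowded pair of partners. Pd(OAc)2 is reduced in the flask to the zerovalent palladium–diphosphine complex, which inserts into the weak C–I bond of 12; 21 then coordinates and the aryl group migrates onto it, a step that the two ortho acetal groups favour because it relieves crowding at the metal, and this forms C4a–C4. Enolate 22 displaces iodide from the aroyl complex of divalent palladium, and C–C reductive elimination forms C4–C3 and returns the catalyst. No ring is closed and no lasting stereocentre is made, since C3 of the diketo tautomer is enolisable and becomes sp2 in 26. Carbonylation has to outrun direct arylation: reductive elimination of a doubly ortho-substituted aryl group with an enolate from a small-bite-angle chelate is slow, whereas insertion is fast under one atmosphere of 21. C-acylation has to prevail over O-acylation: any enol ester formed is itself an acyl donor towards 22, and the second equivalent of 22 deprotonates 24 to the chelated diketonate 23, so all acyl-transfer equilibria drain to the C-acylated product. Forming 22 beforehand with slightly less base than ketone leaves no free silylamide to attack 21 or the aroyl complex, and the 20 given back by the proton transfer can be recovered. The five acetals and four methyl ethers are inert to base, phosphine and 21.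

Step 12
Reactants: 24 protected 2-methoxy-1,3-diketone (chelated enol)
Product: 26 5,7,3',5'-tetrahydroxy-3,6,8,4'-tetramethoxyflavone, via pentahydroxy diketone 25 (not isolated)
Conditions: HCl (ca. 3 M in MeOH), reflux, Ar
Reagents that add atoms: none
Why: Acid-catalysed transacetalisation removes all five methoxymethyl groups. An ortho hydroxyl of 25 then adds to the ring B carbonyl (6-exo-trig hemiketal formation) and loss of water aromatises ring C, the classical cyclodehydration of o-hydroxyaryl 1,3-diketones to flavones. Both ortho hydroxyls are mirror images, so one flavone can form; aryl methyl ethers are stable to methanolic HCl.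

## Compound list

1 | phloroglucinol (benzene-1,3,5-triol) | Oc1cc(O)cc(O)c1 | starting material
2 | 1,3,5-tris(methoxymethoxy)benzene | COCOc1cc(OCOC)cc(OCOC)c1 | intermediate
3 | 2,4,6-tris(methoxymethoxy)phenyllithium | [Li]c1c(OCOC)cc(OCOC)cc1OCOC | intermediate (not isolated)
4 | dimethyl 2,4,6-tris(methoxymethoxy)phenylboronate | COCOc1cc(OCOC)c(B(OC)OC)c(OCOC)c1 | intermediate (not isolated)
5 | 2,4,6-tris(methoxymethoxy)phenol | COCOc1cc(OCOC)c(O)c(OCOC)c1 | intermediate
6 | 2-methoxy-1,3,5-tris(methoxymethoxy)benzene | COCOc1cc(OCOC)c(OC)c(OCOC)c1 | intermediate
7 | 3-methoxy-2,4,6-tris(methoxymethoxy)phenyllithium | [Li]c1c(OCOC)cc(OCOC)c(OC)c1OCOC | intermediate (not isolated)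
8 | dimethyl 3-methoxy-2,4,6-tris(methoxymethoxy)phenylboronate | COCOc1cc(OCOC)c(OC)c(OCOC)c1B(OC)OC | intermediate (not isolated)
9 | 3-methoxy-2,4,6-tris(methoxymethoxy)phenol | COCOc1cc(OCOC)c(OC)c(OCOC)c1O | intermediate
10 | 2,4-dimethoxy-1,3,5-tris(methoxymethoxy)benzene | COCOc1cc(OCOC)c(OC)c(OCOC)c1OC | intermediate
11 | 3,5-dimethoxy-2,4,6-tris(methoxymethoxy)phenyllithium | [Li]c1c(OCOC)c(OC)c(OCOC)c(OC)c1OCOC | intermediate (not isolated)
12 | 2-iodo-4,6-dimethoxy-1,3,5-tris(methoxymethoxy)benzene | COCOc1c(I)c(OCOC)c(OC)c(OCOC)c1OC | intermediate
13 | 3,5-dihydroxy-4-methoxybenzoic acid | COc1c(O)cc(C(=O)O)cc1O | starting material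
14 | methyl 3,5-dihydroxy-4-methoxybenzoate | COC(=O)c1cc(O)c(OC)c(O)c1 | intermediate
15 | methyl 4-methoxy-3,5-bis(methoxymethoxy)benzoate | COCOc1cc(C(=O)OC)cc(OCOC)c1OC | intermediate
16 | methyl methoxyacetate | COCC(=O)OC | starting material
17 | lithium enolate of methyl methoxyacetate (chelated form, α-methoxy oxygen cis to O–Li) | CO/C=C(\[O-])OC.[Li+] | intermediate (not isolated)
18 | lithium enolate of ketoester 19 (chelated form) | COC(=O)/C(OC)=C(\[O-])c1cc(OCOC)c(OC)c(OCOC)c1.[Li+] | intermediate (not isolated)
19 | methyl 2-methoxy-3-[4-methoxy-3,5-bis(methoxymethoxy)phenyl]-3-oxopropanoate (racemic, labile centre) | COC(=O)C(OC)C(=O)c1cc(OCOC)c(OC)c(OCOC)c1 | intermediate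
20 | 2-methoxy-1-[4-methoxy-3,5-bis(methoxymethoxy)phenyl]ethanone | COCC(=O)c1cc(OCOC)c(OC)c(OCOC)c1 | intermediate
21 | carbon monoxide | [C-]#[O+] | starting material
22 | sodium (Z)-enolate of ketone 20 | CO/C=C(\[O-])c1cc(OCOC)c(OC)c(OCOC)c1.[Na+] | intermediate (not isolated)
23 | sodium salt of diketone 24 (chelated diketonate) | COCOc1c(C(=O)/C(OC)=C(\[O-])c2cc(OCOC)c(OC)c(OCOC)c2)c(OCOC)c(OC)c(OCOC)c1OC.[Na+] | intermediate (not isolated)
24 | (E)-1-[3,5-dimethoxy-2,4,6-tris(methoxymethoxy)phenyl]-3-hydroxy-2-methoxy-3-[4-methoxy-3,5-bis(methoxymethoxy)phenyl]prop-2-en-1-one (carbonyl and enol OH on the same side) | COCOc1c(C(=O)/C(OC)=C(\O)c2cc(OCOC)c(OC)c(OCOC)c2)c(OCOC)c(OC)c(OCOC)c1OC | intermediate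
25 | (E)-3-(3,5-dihydroxy-4-methoxyphenyl)-3-hydroxy-2-methoxy-1-(2,4,6-trihydroxy-3,5-dimethoxyphenyl)prop-2-en-1-one (chelated enol) | COc1c(O)c(OC)c(O)c(C(=O)/C(OC)=C(\O)c2cc(O)c(OC)c(O)c2)c1O | intermediate (not isolated)
26 | 5,7,3',5'-tetrahydroxy-3,6,8,4'-tetramethoxyflavone | COc1c(O)cc(-c2oc3c(OC)c(O)c(OC)c(O)c3c(=O)c2OC)cc1O | target

## Step count and least certain steps

Total step count: 12. The longest linear sequence is 8 steps (steps 1–6, 11, 12). The ring B branch contributes 4 steps (7–10) before the union.

**Step 11 (key step).**
- *Risk.* The most likely failure is a stalled catalytic cycle. Oxidative addition into an electron-rich, doubly ortho-substituted C–I bond is slow, and zerovalent palladium saturated with 21 is a poor nucleophile. Metal precipitation and hydrodeiodination could then overtake coupling. Beyond that, the crowded aroyl complex may transfer its acyl group sluggishly, leaving time for aldol self-condensation of the ketone.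
- *Fallback.* It sets out from 10 and 20 and returns at 24, making the same two bonds one after the other by polar chemistry. Compound 10 is lithiated as in step 6 (to 11) and quenched with DMF to give 3,5-dimethoxy-2,4,6-tris(methoxymethoxy)benzaldehyde F1. The lithium enolate of 20 (LiN(i-Pr)2, THF, −78 °C) is added to F1 to give the aldol 3-[3,5-dimethoxy-2,4,6-tris(methoxymethoxy)phenyl]-3-hydroxy-2-methoxy-1-[4-methoxy-3,5-bis(methoxymethoxy)phenyl]propan-1-one F2 as a diastereomer mixture. Buffered Dess–Martin periodinane then oxidises F2 to 24.

**Step 12.**
- *Risk.* The crowded, poorly enolised α-methoxy diketone may suffer acid-catalysed retro-Claisen cleavage by methanol before the ortho acetals are gone. Alternatively, dehydration of the cyclic hemiketal may stay incomplete. The polar tetrahydroxyflavone is also hard to purify from such mixtures.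
- *Fallback.* It sets out from 24 and returns at 26, separating unmasking, ring closure and purification. Compound 24 is hydrolysed with aqueous HCl in THF at 40 °C, where no alcohol nucleophile is present, to crude 25. This is heated with Ac2O and NaOAc, the closing conditions of the Allan–Robinson flavone synthesis. The product is 5,7-diacetoxy-2-(3,5-diacetoxy-4-methoxyphenyl)-3,6,8-trimethoxychromen-4-one F3, which can be crystallised or chromatographed. Catalytic K2CO3 in MeOH under argon then frees 26.

**Step 9.**
- *Risk.* The aryl ester is only a moderate electrophile. The enolate may decompose or condense with regenerated 16 on warming before it attacks 15, which would give low conversion.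
- *Fallback.* It sets out from 15 and returns at 20, so steps 9 and 10 are both bypassed. Compound 15 is converted with MeNH(OMe)·HCl and i-PrMgCl (THF, −20 °C) into the Weinreb amide N,4-dimethoxy-N-methyl-3,5-bis(methoxymethoxy)benzamide F4. This is treated at −78 °C with (methoxymethyl)lithium F5, made by tin–lithium exchange from tributyl(methoxymethyl)stannane and n-BuLi. The chelated tetrahedral adduct collapses to 20 only on work-up.

**Step 4 (and, in the same way, step 2).**
- *Risk.* Doubly ortho-alkoxylated arylboron species are prone to protodeboronation, which would return the starting arene. The very electron-rich phenol may also be over-oxidised by peroxide.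
- *Fallback.* It sets out from 6 and returns at 9, bringing in oxygen by aryl migration to a peracid instead. Compound 6 is lithiated (to 7) and quenched with DMF to give 3-methoxy-2,4,6-tris(methoxymethoxy)benzaldehyde F6. Baeyer–Villiger oxidation with mCPBA and NaHCO3 in CH2Cl2 gives 3-methoxy-2,4,6-tris(methoxymethoxy)phenyl formate F7. Brief K2CO3 in MeOH cleaves the formate to 9.

## Further compounds

F1 | step 11 | 3,5-dimethoxy-2,4,6-tris(methoxymethoxy)benzaldehyde | COCOc1c(C=O)c(OCOC)c(OC)c(OCOC)c1OC
F2 | step 11 | 3-[3,5-dimethoxy-2,4,6-tris(methoxymethoxy)phenyl]-3-hydroxy-2-methoxy-1-[4-methoxy-3,5-bis(methoxymethoxy)phenyl]propan-1-one (mixture of racemic syn and anti isomers) | COCOc1c(C(O)C(OC)C(=O)c2cc(OCOC)c(OC)c(OCOC)c2)c(OCOC)c(OC)c(OCOC)c1OC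
F3 | step 12 | 5,7-diacetoxy-2-(3,5-diacetoxy-4-methoxyphenyl)-3,6,8-trimethoxychromen-4-one | COc1c(OC(C)=O)cc(-c2oc3c(OC)c(OC(C)=O)c(OC)c(OC(C)=O)c3c(=O)c2OC)cc1OC(C)=O
F4 | step 9 | N,4-dimethoxy-N-methyl-3,5-bis(methoxymethoxy)benzamide | CON(C)C(=O)c1cc(OCOC)c(OC)c(OCOC)c1
F5 | step 9 | (methoxymethyl)lithium | [Li]COC
F6 | step 4 | 3-methoxy-2,4,6-tris(methoxymethoxy)benzaldehyde | COCOc1cc(OCOC)c(OC)c(OCOC)c1C=O
F7 | step 4 | 3-methoxy-2,4,6-tris(methoxymethoxy)phenyl formate | COCOc1cc(OCOC)c(OC)c(OCOC)c1OC=O
A1 | alternative 1 | 4-hydroxy-2-isopropoxy-3-methoxy-4-[2-(3,5-diisopropoxy-4-methoxyphenyl)-3-methoxy-4-oxo-4H-pyran-5-yl]cyclobut-2-en-1-one (racemic) | COC1=C(OC(C)C)C(=O)C1(O)c2coc(-c3cc(OC(C)C)c(OC)c(OC(C)C)c3)c(OC)c2=O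
A2 | alternative 1 | 5,8-dihydroxy-7-isopropoxy-3,6-dimethoxy-2-(3,5-diisopropoxy-4-methoxyphenyl)chromen-4-one | COc1c(O)c2c(=O)c(OC)c(-c3cc(OC(C)C)c(OC)c(OC(C)C)c3)oc2c(O)c1OC(C)C
A3 | alternative 1 | 3-isopropoxy-4-methoxycyclobut-3-ene-1,2-dione | COC1=C(OC(C)C)C(=O)C1=O
A4 | alternative 1 | 5-bromo-2-(3,5-diisopropoxy-4-methoxyphenyl)-3-methoxy-4H-pyran-4-one | COc1c(-c2cc(OC(C)C)c(OC)c(OC(C)C)c2)occ(Br)c1=O
A5 | alternative 2 | methyl (Z)-9-[3,5-bis(benzyloxy)-4-methoxyphenyl]-2,4,8-trimethoxy-3,5,7-trioxonon-8-enoate (C2 and C4 labile, unassigned) | COC(=O)C(OC)C(=O)C(OC)C(=O)CC(=O)/C(OC)=C/c1cc(OCc2ccccc2)c(OC)c(OCc2ccccc2)c1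
A6 | alternative 2 | (Z)-2',4',6'-trihydroxy-α,3',5',4-tetramethoxy-3,5-bis(benzyloxy)chalcone | COc1c(O)c(OC)c(O)c(C(=O)/C(OC)=C/c2cc(OCc3ccccc3)c(OC)c(OCc3ccccc3)c2)c1O
A7 | alternative 3 | 5,7-bis(benzyloxy)-6,8-dimethoxy-2,2-dimethyl-4H-1,3-benzodioxin-4-one | CC1(C)OC(=O)c2c(OCc3ccccc3)c(OC)c(OCc3ccccc3)c(OC)c2O1
A8 | alternative 3 | (Z)-{1-[3,5-bis(benzyloxy)-4-methoxyphenyl]-2-methoxyethenyloxy}trimethylsilane | CO/C=C(\O[Si](C)(C)C)c1cc(OCc2ccccc2)c(OC)c(OCc2ccccc2)c1
A9 | alternative 3 | 3,5-bis(benzyloxy)-2,4-dimethoxy-6-(oxomethylidene)cyclohexa-2,4-dien-1-one (quinoketene) | O=C=C1C(=O)C(OC)=C(OCc2ccccc2)C(OC)=C1OCc3ccccc3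
A10 | alternative 3 | 5,7-bis(benzyloxy)-2-[3,5-bis(benzyloxy)-4-methoxyphenyl]-3,6,8-trimethoxychromen-4-one | COc1c(OCc2ccccc2)cc(-c2oc3c(OC)c(OCc4ccccc4)c(OC)c(OCc4ccccc4)c3c(=O)c2OC)cc1OCc1ccccc1
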